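Assumption: (−)-epicatechin 3-O-gallate (ECG, the tea catechin) is taken as a cheap commercial starting material. Numbering: A-ring 5–8, B-ring 3′,4′, galloyl 3″,4″,5″. "4β" means the C-4 substituent is trans to both the 3-O-galloyl group and the 2-aryl ring, as in the target, which is ECG-(4β→6)-ECG-(4β→8)-ECG.

## Retrosynthetic overview

1. Target ⇐ one hydrogenolysis of a fully masked trimer (9 benzyl ethers, 6 diphenylmethylene ketals, 2 C-8 bromines).
2. C-4(middle)–C-8(bottom) bond ⇐ TMSOTf ionisation of a dimer C-4 ether in the presence of protected ECG; attack anti to the 3-O-galloyl group gives 4β.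
3. C-4(top)–C-6(middle) bond ⇐ Ag(I) ionisation of a 4β-benzylthio unit in the presence of an 8-bromo-4β-alkoxy unit; bromine blocks C-8 and the ether is inert to silver.
4. All three units ⇐ ECG masked in one flask: the B-ring catechol and the galloyl vicinal diol are closed together to two 1,3-benzodioxole rings (Ph2CCl2), then the three isolated phenols are benzylated.
5. Ring order: the two dioxole rings form first, are carried through both couplings (six in the trimer) and are opened last. The three pyran rings, all benzene rings and the C-2/C-3 stereocentres come intact from ECG; the C-4 centres are set in steps 3–6.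

## Route

Step 1
Reactants: 1 (−)-epicatechin 3-O-gallate (ECG); 2 dichlorodiphenylmethane; 3 benzyl bromide
Product: 5 protected ECG [5,7,5″-tri-O-benzyl-3′,4′:3″,4″-di-O-(diphenylmethylene)-ECG, 2R,3R], via bis(diphenylmethylene) ketal of ECG 4 (not isolated)
Conditions: Ph2CCl2 (2.3 equiv), K2CO3, MeCN, 25→50 °C; then BnBr (3.6 equiv), K2CO3, Bu4NI (cat.), DMF, 25 °C, same flask
Reagents that add atoms: dichlorodiphenylmethane ClC(Cl)(c1ccccc1)c1ccccc1; benzyl bromide BrCc1ccccc1
Why: Double cyclic ketalisation followed by Williamson benzylation: only the B-ring catechol and the galloyl vicinal diol can close five-membered 1,3-benzodioxole rings on the gem-dichloride, so both rings form in the one operation and exactly the three isolated phenols (5-, 7-, 5″-OH) are left for BnBr, while the mild carbonate conditions leave C-2 and C-3 untouched.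

Step 2
Reactants: 5 protected ECG; 6 N-bromosuccinimide
Product: 7 8-bromo-protected ECG (2R,3R)
Conditions: NBS (1.0 equiv), CH2Cl2, −40→0 °C
Reagents that add atoms: N-bromosuccinimide O=C1CCC(=O)N1Br
Why: Electrophilic aromatic bromination (SEAr) goes to C-8, the most nucleophilic carbon of the 5,7-dialkoxy A-ring, and the bromine later forces Friedel–Crafts attack on this ring to C-6 and stops the ring acting as a C-8 nucleophile, with no stereocentre involved.

Step 3
Reactants: 7 8-bromo-protected ECG; 8 2-ethoxyethanol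
Product: 9 8-bromo-4β-(2-ethoxyethoxy)-protected ECG (2R,3R,4S)
Conditions: DDQ (2 equiv), EtOCH2CH2OH (6 equiv), CH2Cl2, 25 °C
Reagents that add atoms: 2-ethoxyethanol CCOCCO
Why: DDQ benzylic C–H oxidation (hydride abstraction) gives the C-4 cation stabilised by the A-ring and O-1, which the alcohol traps anti to the 3-O-galloyl group and the B-ring, setting C-4 as 4β.

Step 4
Reactants: 9 8-bromo-4β-(2-ethoxyethoxy)-protected ECG; 10 phenylmethanethiol
Product: 11 8-bromo-4β-(benzylsulfanyl)-protected ECG (2R,3S,4S; same spatial arrangement, CIP label at C-3 changes because of sulfur)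
Conditions: BnSH (5 equiv), TMSOTf (0.1 equiv), CH2Cl2, −78 °C, 15 min; Et3N quench
Reagents that add atoms: phenylmethanethiol SCc1ccccc1
Why: Lewis-acid-catalysed SN1 thiolysis (the classical flavan O→S exchange at C-4) passes through the same cation, the thiol adds from the open β-face so C-4 is again 4β, and the thioether is a latent electrophile that only a thiophile switches on.

Step 5
Reactants: 11 8-bromo-4β-(benzylsulfanyl)-protected ECG; 9 8-bromo-4β-(2-ethoxyethoxy)-protected ECG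
Product: 12 dimer: 8-bromo-protected ECG-(4β→6)-[8-bromo-4β-(2-ethoxyethoxy)-protected ECG]
Conditions: AgBF4 (1.3 equiv), 2,6-di-tert-butyl-4-methylpyridine (1.5 equiv), 4 Å MS, CH2Cl2, −40→0 °C; 9 (3 equiv, excess recovered), 11 added over 2 h
Reagents that add atoms: none
Why: Ag(I)-promoted SN1 Friedel–Crafts alkylation (thiophilic activation of a flavan-4-yl sulfide, as in silver-mediated procyanidin couplings): the C-4 cation of 11 attacks the only free A-ring carbon of 9, C-6, from the β-face anti to its 3-O-galloyl group, giving the 4β→6 bond while the 4-alkoxy group of 9 is not ionised by the buffered silver salt.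

Step 6
Reactants: 12 dimer; 5 protected ECG
Product: 13 protected trimer: 8-bromo-protected ECG-(4β→6)-8-bromo-protected ECG-(4β→8)-protected ECG
Conditions: TMSOTf (0.2 equiv), 5 (3 equiv, excess recovered), 4 Å MS, CH2Cl2, −78→−40 °C; Et3N quench
Reagents that add atoms: none
Why: TMSOTf-catalysed SN1 Friedel–Crafts alkylation: ionisation of the 4-alkoxy group gives the C-4 cation of the middle unit, which is attacked by C-8 of 5 (its more accessible and more nucleophilic A-ring carbon) from the β-face anti to the 3-O-galloyl group, setting the 4β→8 linkage.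

Step 7
Reactants: 13 protected trimer
Product: 14 ECG-(4β→6)-ECG-(4β→8)-ECG (target, CNP0183218.1)
Conditions: H2 (1 atm), 20% Pd(OH)2/C, Et3N (2.2 equiv), THF–MeOH–H2O, 25 °C; then AcOH, Sephadex LH-20
Reagents that add atoms: none
Why: Catalytic hydrogenolysis cleaves the nine benzyl ethers and six diphenylmethylene ketals at their benzylic C–O bonds and reduces both aryl C–Br bonds (Et3N takes up HBr), while esters, interflavan bonds and all eight stereocentres are inert.

## Compound list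

1 | (−)-epicatechin 3-O-gallate, (2R,3R) | O=C(O[C@@H]1Cc2c(O)cc(O)cc2O[C@@H]1c1ccc(O)c(O)c1)c1cc(O)c(O)c(O)c1 | starting material
2 | dichlorodiphenylmethane | ClC(Cl)(c1ccccc1)c1ccccc1 | starting material
3 | benzyl bromide | BrCc1ccccc1 | starting material
4 | 3′,4′:3″,4″-di-O-(diphenylmethylene)-ECG (5-, 7-, 5″-OH free) | O=C(O[C@@H]1Cc2c(O)cc(O)cc2O[C@@H]1c1ccc2OC(c3ccccc3)(c3ccccc3)Oc2c1)c1cc2OC(c3ccccc3)(c3ccccc3)Oc2c(O)c1 | intermediate
5 | protected ECG: 5,7,5″-tri-O-benzyl-3′,4′:3″,4″-di-O-(diphenylmethylene)-ECG | O=C(O[C@@H]1Cc2c(OCc3ccccc3)cc(OCc3ccccc3)cc2O[C@@H]1c1ccc2OC(c3ccccc3)(c3ccccc3)Oc2c1)c1cc2OC(c3ccccc3)(c3ccccc3)Oc2c(OCc2ccccc2)c1 | intermediate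
6 | N-bromosuccinimide | O=C1CCC(=O)N1Br | starting material
7 | 8-bromo-protected ECG | O=C(O[C@@H]1Cc2c(OCc3ccccc3)cc(OCc3ccccc3)c(Br)c2O[C@@H]1c1ccc2OC(c3ccccc3)(c3ccccc3)Oc2c1)c1cc2OC(c3ccccc3)(c3ccccc3)Oc2c(OCc2ccccc2)c1 | intermediate
8 | 2-ethoxyethanol | CCOCCO | starting material
9 | 8-bromo-4β-(2-ethoxyethoxy)-protected ECG | O=C(O[C@@H]1[C@@H](OCCOCC)c2c(OCc3ccccc3)cc(OCc3ccccc3)c(Br)c2O[C@@H]1c1ccc2OC(c3ccccc3)(c3ccccc3)Oc2c1)c1cc2OC(c3ccccc3)(c3ccccc3)Oc2c(OCc2ccccc2)c1 | intermediate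
10 | phenylmethanethiol | SCc1ccccc1 | starting material
11 | 8-bromo-4β-(benzylsulfanyl)-protected ECG | O=C(O[C@@H]1[C@@H](SCc3ccccc3)c2c(OCc3ccccc3)cc(OCc3ccccc3)c(Br)c2O[C@@H]1c1ccc2OC(c3ccccc3)(c3ccccc3)Oc2c1)c1cc2OC(c3ccccc3)(c3ccccc3)Oc2c(OCc2ccccc2)c1 | intermediate
12 | dimer: 8-bromo-protected ECG-(4β→6)-[8-bromo-4β-(2-ethoxyethoxy)-protected ECG] | O=C(O[C@@H]1[C@@H](c2c(OCc4ccccc4)c(Br)c3c(c2OCc4ccccc4)[C@H](OCCOCC)[C@@H](OC(=O)c2cc4OC(c5ccccc5)(c5ccccc5)Oc4c(OCc4ccccc4)c2)[C@@H](c2ccc4OC(c5ccccc5)(c5ccccc5)Oc4c2)O3)c2c(OCc3ccccc3)cc(OCc3ccccc3)c(Br)c2O[C@@H]1c1ccc2OC(c3ccccc3)(c3ccccc3)Oc2c1)c1cc2OC(c3ccccc3)(c3ccccc3)Oc2c(OCc2ccccc2)c1 | intermediate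
13 | protected trimer: 8-bromo-protected ECG-(4β→6)-8-bromo-protected ECG-(4β→8)-protected ECG | O=C(O[C@@H]1[C@@H](c2c(OCc4ccccc4)c(Br)c3c(c2OCc4ccccc4)[C@H](c2c(OCc5ccccc5)cc(OCc5ccccc5)c4c2O[C@H](c2ccc5OC(c6ccccc6)(c6ccccc6)Oc5c2)[C@H](OC(=O)c2cc5OC(c6ccccc6)(c6ccccc6)Oc5c(OCc5ccccc5)c2)C4)[C@@H](OC(=O)c2cc4OC(c5ccccc5)(c5ccccc5)Oc4c(OCc4ccccc4)c2)[C@@H](c2ccc4OC(c5ccccc5)(c5ccccc5)Oc4c2)O3)c2c(OCc3ccccc3)cc(OCc3ccccc3)c(Br)c2O[C@@H]1c1ccc2OC(c3ccccc3)(c3ccccc3)Oc2c1)c1cc2OC(c3ccccc3)(c3ccccc3)Oc2c(OCc2ccccc2)c1 | intermediate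
14 | ECG-(4β→6)-ECG-(4β→8)-ECG | O=C(O[C@@H]1[C@@H](c2c(O)cc3c(c2O)[C@H](c2c(O)cc(O)c4c2O[C@H](c2ccc(O)c(O)c2)[C@H](OC(=O)c2cc(O)c(O)c(O)c2)C4)[C@@H](OC(=O)c2cc(O)c(O)c(O)c2)[C@@H](c2ccc(O)c(O)c2)O3)c2c(O)cc(O)cc2O[C@@H]1c1ccc(O)c(O)c1)c1cc(O)c(O)c(O)c1 | target

## Step count and risks

Total steps: 7. Longest linear sequence: 7 (steps 1–7 lie on one line; 9 and 5 re-enter as coupling partners in steps 5 and 6).

Steps most likely to fail:

**Step 5.** The attack is on a hindered, bromine-deactivated C-6; 11 can self-condense; the 4-alkoxy group of 9 may leak. Fallback: give up the two orthogonal leaving groups and install the second one after the C–C bond exists. It sets out from 7 and 11. Silver-promoted coupling of 11 with excess bromide 7, which has no leaving group and can react only at C-6, gives the 4β→6 dimer with an unsubstituted C-4 on the lower unit F1. Late-stage DDQ oxidation of F1 in the presence of 8 then functionalises the only benzylic CH2 left (C-4 of the lower unit; the C-4–H of the upper unit is tertiary and buried between two aryl rings). The route is rejoined at 12.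

**Step 6.** The dimeric electrophile is bulky, acid can also cleave the existing interflavan bond, and C-8/C-6 selectivity is not guaranteed. Fallback: change the nucleophile from the benzylated to the phenolic series so that a much weaker acid suffices. It sets out from 12 and from 4, which is isolated by stopping step 1 before the benzylation. Condensation of 12 with the free-phenol A-ring of 4 (Yb(OTf)3, THF, 0 °C) gives the trimer with a phenolic bottom unit F2. F2 is hydrogenolysed under the conditions of step 7 and the route is rejoined at 14.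

**Step 1.** A one-flask double ring closure plus tri-benzylation on a base-sensitive catechin may give incomplete ketalisation, C-benzylation or C-2 epimerisation. Fallback: invert the order, ethers first and rings second, with boron masking. It sets out from 1. The catechol and the galloyl vicinal diol are tied up as phenylboronate esters (PhB(OH)2, 4 Å MS, DMF), the three remaining phenols are benzylated with 3 (K2CO3), and the boronates are washed out (aqueous sorbitol/Na2CO3) to give 5,7,5″-tri-O-benzyl-ECG F3. Ketalisation of the two free diol pairs of F3 with 2 closes both dioxole rings and returns to 5.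

Further compounds
F1 | step 5 | dimer: 8-bromo-protected ECG-(4β→6)-8-bromo-protected ECG (lower unit C-4 is CH2) | O=C(O[C@@H]1[C@@H](c2c(OCc4ccccc4)c(Br)c3c(c2OCc4ccccc4)C[C@@H](OC(=O)c2cc4OC(c5ccccc5)(c5ccccc5)Oc4c(OCc4ccccc4)c2)[C@@H](c2ccc4OC(c5ccccc5)(c5ccccc5)Oc4c2)O3)c2c(OCc3ccccc3)cc(OCc3ccccc3)c(Br)c2O[C@@H]1c1ccc2OC(c3ccccc3)(c3ccccc3)Oc2c1)c1cc2OC(c3ccccc3)(c3ccccc3)Oc2c(OCc2ccccc2)c1
F2 | step 6 | trimer as 13 but with free 5-, 7- and 5″-hydroxyls on the bottom unit | O=C(O[C@@H]1[C@@H](c2c(OCc4ccccc4)c(Br)c3c(c2OCc4ccccc4)[C@H](c2c(O)cc(O)c4c2O[C@H](c2ccc5OC(c6ccccc6)(c6ccccc6)Oc5c2)[C@H](OC(=O)c2cc5OC(c6ccccc6)(c6ccccc6)Oc5c(O)c2)C4)[C@@H](OC(=O)c2cc4OC(c5ccccc5)(c5ccccc5)Oc4c(OCc4ccccc4)c2)[C@@H](c2ccc4OC(c5ccccc5)(c5ccccc5)Oc4c2)O3)c2c(OCc3ccccc3)cc(OCc3ccccc3)c(Br)c2O[C@@H]1c1ccc2OC(c3ccccc3)(c3ccccc3)Oc2c1)c1cc2OC(c3ccccc3)(c3ccccc3)Oc2c(OCc2ccccc2)c1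
F3 | step 1 | 5,7,5″-tri-O-benzyl-ECG (B-ring catechol and galloyl 3″,4″-diol free) | O=C(O[C@@H]1Cc2c(OCc3ccccc3)cc(OCc3ccccc3)cc2O[C@@H]1c1ccc(O)c(O)c1)c1cc(O)c(O)c(OCc2ccccc2)c1
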